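(The readings were computed with made-up constants.)

The south-east run holds 3.00 times the Sub of the north run, yet at 0.88 min it shows 1.79 times its Prd, a smaller ratio than that of the charges.

| flask | Sub | Rgt | Cat | time |
|---|---|---|---|---|
| north | 0.250 M | 0.750 M | 5.00 × 10⁻⁴ M |  |
| south-east | 0.750 M | 0.750 M | 5.00 × 10⁻⁴ M |  |
| north-west | 0.250 M | 0.750 M | 1.60 × 10⁻⁴ M | 5.3 min |

| run | time / min | [Prd] / M |
|---|---|---|
| north run | 0.88 | 0.0604 |
| north run | 1.8 | 0.0989 |
| north run | 2.6 | 0.1230 |
| north run | 3.5 | 0.1427 |
| north run | 4.4 | 0.1569 |
| north run | 5.3 | 0.1652 |
| south-east run | 0.88 | 0.1081 |
| south-east run | 1.8 | 0.1749 |
| south-east run | 2.6 | 0.2093 |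
| south-east run | 3.5 | 0.2496 |
| south-east run | 4.4 | 0.2811 |
| south-east run | 5.3 | 0.3017 |

(scatter of a reading: 0.002 M)

- how the opening rate goes with [Sub] round the charge of the north run: the exponent of the rate at two percent of Sub gone to Prd (one fixed amount of Prd, the same in the runs compared)
- Prd in the north-west run at 5.3 min, as a share of the Sub charged
- which of these the readings show (two substrates go astray together / the by-product ties up the catalyst / an uncatalysed path runs beside)

- Overall: Sub + Rgt -> Prd, with Cat as catalyst.
- Constant volume, constant temperature.
- Readings of a species count what is bound in complexes too.
- An order is taken over about fifteen percent of the charge, up and down.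

Sub is the first setting. By hand, a rate in step with Sub gives the ratio of the charges, but the first readings give an exponent of 0.530, taken across the two charges and at one time, not at one amount of Prd, and I take that as my rough opening order. The comparison also drifts inside the north run. Its mean rate falls 4.39-fold from the first stretch to the stretch after 2.6 min, while the product of Sub and Rgt falls 2.47-fold, less than the rate. I read this as something that grows with Prd slowing the north run, so I choose the by-product tying up the catalyst.

Cat is the second setting, and the north-west run cuts it. I assume the rate goes with the Cat charge, so that flasks with equal Sub and Rgt charges make equal Prd at equal scaled time. At 5.3 min the north-west run has then reached 1.70 min on the north clock, its time scaled by its Cat charge over that of the north run. That falls between the north readings at 0.88 min and 1.8 min. The reading at 1.8 min is 39.6% of the Sub, and the straight chord between the two readings gives 37.8%. The curve bends, so I expect a share between these, and a single reading carries a scatter of 0.800% of this Sub charge.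

The forecast gives 38%, inside my bracket, with the same scaling: “Since rate scales with Cat, time scales too”. It also chooses the by-product ties up the catalyst, but its order of 0.69 is higher than my rough one.

The north-west run gives 38.9% of its Sub, between my two figures.

    Cat + Sub ⇌ Cat.Sub, settled at all times (4.080 /M)
    Cat.Sub + Rgt → Prd + Cat + Byp (618.0 /M/min)
    Cat + Byp ⇌ Cat.Byp, settled at all times (22.80 /M)

The readings show that the by-product ties up the catalyst, and the opening order round the north charge is 0.54, while across the two charges the south-east rate is 1.5 times the north rate at that same amount of Prd. The south-east run carries the Cat charge of the north run, so a scaled time there equals its own time, though its Sub charge differs and its Prd is read from its own curve. At 1.70 min it stands short of 2.11 min, its time for a quarter of its Sub, and its nearest reading, at 1.8 min, is 23.3% of its Sub.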